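The naphthalene ring carrying C1'–C4' is disconnected at C1'–C2' and C3'–C4'. C1' sits between C5 of the isoquinoline arene and C8a', so before annulation it is a doubly benzylic CH2 whose anion lies ortho to the ester carbon that becomes oxygenated C4'. In one operation this anion adds to methyl but-2-ynoate and the allenolate formed acylates on that ester, giving the aromatic, correctly oxygenated naphthol. The precursor is a diarylmethane: a methyl 6-methoxybenzoate joined through CH2 to a dimethoxyphenyl ring bearing the (S)-2-(dibenzylamino)propyl chain, assembled by Negishi coupling. The dihydroisoquinoline is closed last by Bischler–Napieralski cyclization.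

Key step: step 6

Assumption: the target string fixes only C3 (S) and leaves the hindered C5–C1' biaryl axis open, so the route sets C3 from the aziridine and should give both rotamers about that axis (diastereomers from compound 15 onwards), separable by chromatography at the end if one is wanted.

Step 1
Reactants: 1 1-bromo-3,5-dimethoxybenzene; 2 tert-butyl (S)-2-methylaziridine-1-carboxylate
Product: 4 tert-butyl (S)-[1-(3,5-dimethoxyphenyl)propan-2-yl]carbamate, via Grignard reagent 3 (not isolated)
Conditions: Mg, THF, reflux; then 2, CuBr·SMe2 (10 mol%), THF, −30 to 0 °C; aq NH4Cl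
Reagents that add atoms: none
Why: Copper-catalysed SN2 ring opening of an N-acyl-activated aziridine by an aryl Grignard reagent occurs at the unsubstituted CH2, so the nitrogen-bearing stereocentre is not touched and stays S.

Step 2
Reactants: 4 tert-butyl (S)-[1-(3,5-dimethoxyphenyl)propan-2-yl]carbamate
Product: 5 tert-butyl (S)-[1-(2-bromo-3,5-dimethoxyphenyl)propan-2-yl]carbamate
Conditions: NBS (1.0 equiv), MeCN, 0 °C
Reagents that add atoms: N-bromosuccinimide, O=C1CCC(=O)N1Br
Why: Electrophilic aromatic bromination of a 5-alkylresorcinol dimethyl ether goes to the two equivalent positions that are para to one methoxy group and ortho to the side chain, not to the position crowded by both methoxy groups, and the carbamate tolerates NBS, which is why bromination precedes the change of nitrogen protection.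

Step 3
Reactants: 5 tert-butyl (S)-[1-(2-bromo-3,5-dimethoxyphenyl)propan-2-yl]carbamate
Product: 7 (S)-N,N-dibenzyl-1-(2-bromo-3,5-dimethoxyphenyl)propan-2-amine, via amine hydrochloride 6 (not isolated)
Conditions: HCl (4 M in dioxane), rt; evaporate; BnBr (2.5 equiv), K2CO3, MeCN, reflux
Reagents that add atoms: benzyl bromide, BrCc1ccccc1
Why: Acidolysis of the Boc group and exhaustive N-alkylation of the crude primary amine give a tertiary amine without an acidic N–H, as the later amide-base step requires; the stereocentre is not involved.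

Step 4
Reactants: 8 methyl 2-methoxy-6-methylbenzoate
Product: 9 methyl 2-(bromomethyl)-6-methoxybenzoate
Conditions: NBS (1.05 equiv), AIBN (5 mol%), PhCF3, 85 °C
Reagents that add atoms: N-bromosuccinimide, O=C1CCC(=O)N1Br
Why: Wohl–Ziegler radical bromination at the only benzylic position; the bromide is used promptly because prolonged heating would lactonize it to the phthalide.

Step 5
Reactants: 9 methyl 2-(bromomethyl)-6-methoxybenzoate; 7 (S)-N,N-dibenzyl-1-(2-bromo-3,5-dimethoxyphenyl)propan-2-amine
Product: 11 methyl 2-{2-[(2S)-2-(dibenzylamino)propyl]-4,6-dimethoxybenzyl}-6-methoxybenzoate, via benzylzinc bromide 10 (not isolated)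
Conditions: Zn dust, LiCl, THF, 0 °C to rt; then 7, Pd(OAc)2 (2 mol%), SPhos (4 mol%), THF, 50 °C
Reagents that add atoms: none
Why: Negishi sp3–sp2 coupling: zinc inserts into the benzylic C–Br bond without touching the ester, the zerovalent palladium/SPhos catalyst formed in the flask is suited to oxidative addition into a di-ortho-substituted electron-rich aryl bromide, and a benzylzinc reagent has no β-hydrogen to lose.

Step 6
Reactants: 11 methyl 2-{2-[(2S)-2-(dibenzylamino)propyl]-4,6-dimethoxybenzyl}-6-methoxybenzoate; 12 methyl but-2-ynoate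
Product: 15 methyl 4-{2-[(2S)-2-(dibenzylamino)propyl]-4,6-dimethoxyphenyl}-1-hydroxy-8-methoxy-3-methyl-2-naphthoate, via lithiated diarylmethane 13 (not isolated), via lithium allenolate 14 (not isolated)
Conditions: LiN(iPr)2 (1.2 equiv), THF, −78 °C; then 12 (1.2 equiv), −78 °C to rt; aq NH4Cl
Reagents that add atoms: none
Why: The amide base removes the doubly benzylic proton of 11, acidified by both aryl rings and the ortho ester, to give the delocalized anion 13; this adds in conjugate fashion to the methyl-bearing sp carbon of 12 (bond C1'–C2'), the α-carbon of allenolate 14 acylates on the adjacent benzoate (bond C3'–C4') with loss of methoxide, and removal of the acidic C1' proton of the resulting 4H-naphthalen-1-one gives the naphtholate without any oxidant. The closest known reaction type is the Michael–Dieckmann (Staunton–Weinreb) annulation of ortho-toluate anions with unsaturated esters, run here with an acceptor at the alkyne oxidation level. The ring made of C1', C2', C3', C4', C4a' and C8a' closes by 6-exo-trig acyl substitution, and only the benzoate ortho to the carbanion can be reached through a six-membered transition state. No stereocentre is created, but the C5–C1' axis becomes hindered on aromatization and is not controlled, so both rotamers should form. The step needs β-selective conjugate addition in preference to 1,2-addition or proton abstraction from the propargylic methyl group; the polarization of the ynoate, the soft and hindered nature of the anion and the low temperature should secure this, and attack at the central carbon of any allenoate formed by isomerization would lead to the same ring. The tertiary dibenzylamine has no acidic proton, and the benzoate, shielded by two ortho substituents, should not self-condense.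

Step 7
Reactants: 15 methyl 4-{2-[(2S)-2-(dibenzylamino)propyl]-4,6-dimethoxyphenyl}-1-hydroxy-8-methoxy-3-methyl-2-naphthoate
Product: 17 4-{2-[(2S)-2-(dibenzylamino)propyl]-4,6-dimethoxyphenyl}-8-methoxy-3-methylnaphthalen-1-ol, via hydroxy acid 16 (not isolated)
Conditions: KOH, ethylene glycol/H2O, 120 °C, argon; then aq HCl to pH 1, 100 °C
Reagents that add atoms: none
Why: Saponification followed by thermal decarboxylation of an ortho-hydroxy aryl carboxylic acid, which proceeds through ipso protonation at C3' (a β-keto acid in its keto form) and should be eased by the electron-rich naphthol and by relief of crowding between the flanking hydroxyl and methyl groups; aryl methyl ethers and the tertiary amine tolerate both stages.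

Step 8
Reactants: 17 4-{2-[(2S)-2-(dibenzylamino)propyl]-4,6-dimethoxyphenyl}-8-methoxy-3-methylnaphthalen-1-ol
Product: 18 (2S)-N,N-dibenzyl-1-[2-(4,5-dimethoxy-2-methylnaphthalen-1-yl)-3,5-dimethoxyphenyl]propan-2-amine
Conditions: NaH (1.2 equiv), DMF, 0 °C; MeI (1.2 equiv), 0 °C to rt
Reagents that add atoms: iodomethane, CI
Why: Williamson O-methylation of the naphtholate, which is far more nucleophilic than the hindered tertiary dibenzylamine, so quaternization should not compete at this stoichiometry and temperature.

Step 9
Reactants: 18 (2S)-N,N-dibenzyl-1-[2-(4,5-dimethoxy-2-methylnaphthalen-1-yl)-3,5-dimethoxyphenyl]propan-2-amine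
Product: 20 N-{(2S)-1-[2-(4,5-dimethoxy-2-methylnaphthalen-1-yl)-3,5-dimethoxyphenyl]propan-2-yl}acetamide, via primary amine 19 (not isolated)
Conditions: H2 (1–3 atm), Pd(OH)2/C, MeOH, rt; filter, evaporate; Ac2O, Et3N, CH2Cl2, 0 °C to rt
Reagents that add atoms: acetic anhydride, CC(=O)OC(C)=O
Why: Hydrogenolysis of both N-benzyl C–N bonds (the stereocentre is homobenzylic and is not cleaved) followed by N-acetylation of the crude primary amine.

Step 10
Reactants: 20 N-{(2S)-1-[2-(4,5-dimethoxy-2-methylnaphthalen-1-yl)-3,5-dimethoxyphenyl]propan-2-yl}acetamide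
Product: 21 O-methylancistrocladinine [(3S)-5-(4,5-dimethoxy-2-methylnaphthalen-1-yl)-6,8-dimethoxy-1,3-dimethyl-3,4-dihydroisoquinoline]
Conditions: POCl3 (3 equiv), 2,4,6-collidine, MeCN, reflux
Reagents that add atoms: none
Why: Bischler–Napieralski cyclodehydration, in which the activated amide attacks the only free position ortho to the side chain, a carbon that is ortho to one methoxy group and para to the other; C3 carries no proton that these conditions can remove, so its S configuration is kept.

Compound list
1 | 1-bromo-3,5-dimethoxybenzene | COc1cc(Br)cc(OC)c1 | starting material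
2 | tert-butyl (S)-2-methylaziridine-1-carboxylate | C[C@H]1CN1C(=O)OC(C)(C)C | starting material
3 | (3,5-dimethoxyphenyl)magnesium bromide | COc1cc([Mg]Br)cc(OC)c1 | intermediate
4 | tert-butyl (S)-[1-(3,5-dimethoxyphenyl)propan-2-yl]carbamate | COc1cc(C[C@H](C)NC(=O)OC(C)(C)C)cc(OC)c1 | intermediate
5 | tert-butyl (S)-[1-(2-bromo-3,5-dimethoxyphenyl)propan-2-yl]carbamate | COc1cc(OC)c(Br)c(C[C@H](C)NC(=O)OC(C)(C)C)c1 | intermediate
6 | (S)-1-(2-bromo-3,5-dimethoxyphenyl)propan-2-amine hydrochloride | COc1cc(OC)c(Br)c(C[C@H](C)[NH3+])c1.[Cl-] | intermediate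
7 | (S)-N,N-dibenzyl-1-(2-bromo-3,5-dimethoxyphenyl)propan-2-amine | COc1cc(OC)c(Br)c(C[C@H](C)N(Cc2ccccc2)Cc2ccccc2)c1 | intermediate
8 | methyl 2-methoxy-6-methylbenzoate | COC(=O)c1c(C)cccc1OC | starting material
9 | methyl 2-(bromomethyl)-6-methoxybenzoate | COC(=O)c1c(CBr)cccc1OC | intermediate
10 | [3-methoxy-2-(methoxycarbonyl)benzyl]zinc bromide | COC(=O)c1c(C[Zn]Br)cccc1OC | intermediate
11 | methyl 2-{2-[(2S)-2-(dibenzylamino)propyl]-4,6-dimethoxybenzyl}-6-methoxybenzoate | COC(=O)c1c(OC)cccc1Cc1c(OC)cc(OC)cc1C[C@H](C)N(Cc1ccccc1)Cc1ccccc1 | intermediate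
12 | methyl but-2-ynoate | CC#CC(=O)OC | starting material
13 | lithiated diarylmethane (C-lithio form of 11 at the diarylmethyl carbon) | COC(=O)c1c(OC)cccc1C([Li])c1c(OC)cc(OC)cc1C[C@H](C)N(Cc1ccccc1)Cc1ccccc1 | intermediate
14 | lithium allenolate (conjugate adduct of 13 and 12) | COC(=O)c1c(OC)cccc1C(C(C)=C=C(OC)O[Li])c1c(OC)cc(OC)cc1C[C@H](C)N(Cc1ccccc1)Cc1ccccc1 | intermediate
15 | methyl 4-{2-[(2S)-2-(dibenzylamino)propyl]-4,6-dimethoxyphenyl}-1-hydroxy-8-methoxy-3-methyl-2-naphthoate | COC(=O)c1c(C)c(-c2c(OC)cc(OC)cc2C[C@H](C)N(Cc2ccccc2)Cc2ccccc2)c2cccc(OC)c2c1O | intermediate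
16 | 4-{2-[(2S)-2-(dibenzylamino)propyl]-4,6-dimethoxyphenyl}-1-hydroxy-8-methoxy-3-methyl-2-naphthoic acid | OC(=O)c1c(C)c(-c2c(OC)cc(OC)cc2C[C@H](C)N(Cc2ccccc2)Cc2ccccc2)c2cccc(OC)c2c1O | intermediate
17 | 4-{2-[(2S)-2-(dibenzylamino)propyl]-4,6-dimethoxyphenyl}-8-methoxy-3-methylnaphthalen-1-ol | Cc1cc(O)c2c(OC)cccc2c1-c1c(OC)cc(OC)cc1C[C@H](C)N(Cc1ccccc1)Cc1ccccc1 | intermediate
18 | (2S)-N,N-dibenzyl-1-[2-(4,5-dimethoxy-2-methylnaphthalen-1-yl)-3,5-dimethoxyphenyl]propan-2-amine | Cc1cc(OC)c2c(OC)cccc2c1-c1c(OC)cc(OC)cc1C[C@H](C)N(Cc1ccccc1)Cc1ccccc1 | intermediate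
19 | (2S)-1-[2-(4,5-dimethoxy-2-methylnaphthalen-1-yl)-3,5-dimethoxyphenyl]propan-2-amine | Cc1cc(OC)c2c(OC)cccc2c1-c1c(OC)cc(OC)cc1C[C@H](C)N | intermediate
20 | N-{(2S)-1-[2-(4,5-dimethoxy-2-methylnaphthalen-1-yl)-3,5-dimethoxyphenyl]propan-2-yl}acetamide | Cc1cc(OC)c2c(OC)cccc2c1-c1c(OC)cc(OC)cc1C[C@H](C)NC(C)=O | intermediate
21 | O-methylancistrocladinine, (3S)-5-(4,5-dimethoxy-2-methylnaphthalen-1-yl)-6,8-dimethoxy-1,3-dimethyl-3,4-dihydroisoquinoline | COc1cc(OC)c(-c2c(C)cc(OC)c3c(OC)cccc23)c2c1C(C)=N[C@@H](C)C2 | target

Total step count: 10. Longest linear sequence: 9 steps (steps 1, 2, 3, 5, 6, 7, 8, 9, 10); step 4 supplies the second coupling partner.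

Steps most likely to fail

Step 6 (key step). The hindered anion may take a proton from the propargylic methyl group of the ynoate or attack its ester carbonyl in place of conjugate addition, or the adduct may not close. The fallback runs from 11 back to 15. Anion 13 is generated as before and treated with methyl (E)-but-2-enoate, the classical alkene-level Michael–Dieckmann partner. This should give methyl 4-{2-[(2S)-2-(dibenzylamino)propyl]-4,6-dimethoxyphenyl}-1-hydroxy-8-methoxy-3-methyl-3,4-dihydronaphthalene-2-carboxylate F1 as a mixture of diastereomers. After protonation of the amine with one equivalent of TFA, DDQ in dioxane removes the hydrogens at C1' and C2' and delivers 15.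

Step 5. Oxidative addition into the di-ortho-substituted, electron-rich C–Br bond may be slow, leaving the benzylzinc reagent to homocouple or be protonated. The fallback runs from 9 and 7 back to 11 by carbonyl addition instead of cross-coupling. Oxidation of 9 with N-methylmorpholine N-oxide in MeCN gives methyl 2-formyl-6-methoxybenzoate F2. Bromine–lithium exchange on 7 (n-BuLi, THF, −78 °C) gives the aryllithium F3, which adds to the aldehyde of F2; the alkoxide then lactonizes onto the neighbouring ester to give the 3-aryl-7-methoxyphthalide F4. Ionic hydrogenation (Et3SiH, TFA, CH2Cl2), which leaves N-benzyl groups intact, opens the lactone at the electron-rich benzylic C–O bond to the 2-benzylbenzoic acid F5. TMSCHN2 in toluene/MeOH then re-forms the methyl ester 11.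

Step 7. Saponification may stall because the ester carbonyl is flanked on both sides and deactivated by the adjacent naphtholate, or loss of CO2 may be slow while the hot naphtholate oxidizes in air. The fallback runs from 11 back to 17. The annulation of step 6 is run with tert-butyl but-2-ynoate in place of 12, giving tert-butyl 4-{2-[(2S)-2-(dibenzylamino)propyl]-4,6-dimethoxyphenyl}-1-hydroxy-8-methoxy-3-methyl-2-naphthoate F6. TFA in CH2Cl2 removes the tert-butyl group without nucleophilic attack at the shielded carbonyl, and warming the resulting acid 16 in toluene completes decarboxylation to 17.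

Further compounds
F1 | step 6 | methyl 4-{2-[(2S)-2-(dibenzylamino)propyl]-4,6-dimethoxyphenyl}-1-hydroxy-8-methoxy-3-methyl-3,4-dihydronaphthalene-2-carboxylate | COC(=O)C1=C(O)c2c(OC)cccc2C(c2c(OC)cc(OC)cc2C[C@H](C)N(Cc2ccccc2)Cc2ccccc2)C1C
F2 | step 5 | methyl 2-formyl-6-methoxybenzoate | COC(=O)c1c(C=O)cccc1OC
F3 | step 5 | {2-[(2S)-2-(dibenzylamino)propyl]-4,6-dimethoxyphenyl}lithium | COc1cc(OC)c([Li])c(C[C@H](C)N(Cc2ccccc2)Cc2ccccc2)c1
F4 | step 5 | 3-{2-[(2S)-2-(dibenzylamino)propyl]-4,6-dimethoxyphenyl}-7-methoxyisobenzofuran-1(3H)-one | COc1cccc2c1C(=O)OC2c1c(OC)cc(OC)cc1C[C@H](C)N(Cc1ccccc1)Cc1ccccc1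
F5 | step 5 | 2-{2-[(2S)-2-(dibenzylamino)propyl]-4,6-dimethoxybenzyl}-6-methoxybenzoic acid | OC(=O)c1c(OC)cccc1Cc1c(OC)cc(OC)cc1C[C@H](C)N(Cc1ccccc1)Cc1ccccc1
F6 | step 7 | tert-butyl 4-{2-[(2S)-2-(dibenzylamino)propyl]-4,6-dimethoxyphenyl}-1-hydroxy-8-methoxy-3-methyl-2-naphthoate | CC(C)(C)OC(=O)c1c(C)c(-c2c(OC)cc(OC)cc2C[C@H](C)N(Cc2ccccc2)Cc2ccccc2)c2cccc(OC)c2c1O
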